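**Retrosynthetic overview**
1. Target 35 comes from macrocycle 31 by acetylation and an SN2′ chloride transposition (C6–O to C16–Cl, new C5=C6); the ten-membered ring is closed last by a Nozaki–Hiyama–Kishi reaction at C2–C3.
2. The spiro-epoxide, C12–O and C14–O are grown on ring A from an α′-aminomethyl enone (Mannich, boronate-tethered oxa-Michael from C2–OH, elimination, Luche reduction, directed epoxidation).
3. The γ-lactone comes from propanoate enolate addition to the C8 ketone and lactonisation onto O7, after an acetonide migration has told O9 (acetate) from O7.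
4. C6–C7 is an aldol of the dihydroxyacetone unit (C7–C8–C9) with dienal 11 (C3–C6, C16); C9–C10 is the key metal-free asymmetric Mukaiyama–Michael desymmetrisation of achiral dienone 4 with enol silane 6 (sets C1, C9, C10).
5. Ring order: ring A (carbocycle of 4, present from the start), then γ-lactone (step 16), then oxirane (step 20), then ten-membered ring (step 22).

Assumption 1: briarane numbering (C1–C20) is used for every intermediate; "as in 35" means the same spatial arrangement as in the target, and the SMILES carry the exact configuration.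
Assumption 2: the hand of the imidodiphosphorimidate catalyst in step 9 is fixed by screening so that 12 has the configuration drawn; 1, 5, 7 and 18 are bought.
Assumption 3: C6 (from step 10) and C11 (steps 15–17) are carried as epimer mixtures, written without a descriptor, because both centres are later erased; C17 is a mixture from step 14 until it is equilibrated in step 18.

**Step 1**
Reactants: 1 1-methylcyclohexa-2,5-diene-1-carboxylic acid
Product: 2 (1-methylcyclohexa-2,5-dien-1-yl)methanol
Conditions: LiAlH4, THF, 0 °C to rt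
Reagents that add atoms: none
Why: Hydride reduction of the acid to the primary alcohol (future C2); the skipped diene is inert.

**Step 2**
Reactants: 2 (1-methylcyclohexa-2,5-dien-1-yl)methanol
Product: 3 TBS ether of 2
Conditions: TBSCl, imidazole, DMF, rt
Reagents that add atoms: tert-butyldimethylsilyl chloride, CC(C)(C)[Si](C)(C)Cl
Why: Standard silylation; the neopentyl TBS ether survives the Lewis acid, enolate and mild acid steps and falls off in step 16.

**Step 3**
Reactants: 3 TBS ether of 2
Product: 4 4-(TBS-oxymethyl)-4-methylcyclohexa-2,5-dien-1-one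
Conditions: Rh2(C6H10NO)4 (dirhodium tetracaprolactamate, 1 mol %), t-BuOOH (70 % aq.), K2CO3, CH2Cl2, rt
Reagents that add atoms: tert-butyl hydroperoxide, CC(C)(C)OO
Why: Radical allylic oxidation of the doubly allylic CH2 gives the cross-conjugated dienone; the quaternary carbon blocks aromatisation and 4 keeps a mirror plane (achiral).

**Step 4**
Reactants: 5 2,2-dimethyl-1,3-dioxan-5-one
Product: 6 TBS enol ether of 5
Conditions: TBSOTf, Et3N, CH2Cl2, 0 °C
Reagents that add atoms: tert-butyldimethylsilyl trifluoromethanesulfonate, CC(C)(C)[Si](C)(C)OS(=O)(=O)C(F)(F)F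
Why: Soft enolisation of the symmetric ketone gives a single enol silane.

**Step 5**
Reactants: 7 but-3-yn-1-ol
Product: 8 4-iodobut-3-yn-1-ol
Conditions: N-iodosuccinimide, AgNO3 (10 mol %), acetone, rt
Reagents that add atoms: N-iodosuccinimide, O=C1CCC(=O)N1I
Why: Silver-catalysed iodination of the terminal alkyne C–H.

**Step 6**
Reactants: 8 4-iodobut-3-yn-1-ol
Product: 9 (Z)-4-iodobut-3-en-1-ol
Conditions: 2-nitrobenzenesulfonylhydrazide, Et3N, THF/i-PrOH, rt
Reagents that add atoms: none
Why: Diimide syn-hydrogenation of the iodoalkyne gives only the Z-iodoalkene and leaves the carbon–iodine bond intact.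

**Step 7**
Reactants: 9 (Z)-4-iodobut-3-en-1-ol
Product: 10 (Z)-4-iodobut-3-enal
Conditions: Dess–Martin periodinane, CH2Cl2, 0 °C; cold NaHCO3 wash
Reagents that add atoms: none
Why: Mild neutral oxidation avoids conjugation of the β,γ-alkene; the aldehyde is used at once.

**Step 8**
Reactants: 10 (Z)-4-iodobut-3-enal
Product: 11 (3Z)-4-iodo-2-methylidenebut-3-enal
Conditions: 37 % aq. CH2O, pyrrolidine (10 mol %), 4-(dimethylamino)benzoic acid (20 mol %), CH2Cl2, 40 °C; used at once
Reagents that add atoms: formaldehyde, C=O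
Why: Amine-catalysed Mannich-type α-methylenation of the aldehyde installs C16 as the exocyclic methylene; the Z-iodo terminus makes the diene a poor Diels–Alder partner.

**Step 9**
Reactants: 4 4-(TBS-oxymethyl)-4-methylcyclohexa-2,5-dien-1-one; 6 TBS enol ether of 5
Product: 12 C9–C10 Michael adduct (ring A as TBS dienol ether; free C8 ketone)
Conditions: imidodiphosphorimidate acid (IDPi from 3,3′-bis[3,5-bis(trifluoromethyl)phenyl]-BINOL, N-SO2CF3; 2 mol %; the enantiomer that leads to 12), 6 (1.2 equiv), PhMe, −78 °C; Et3N quench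
Reagents that add atoms: none
Why: Proposed new method: the confined acid is silylated by 6 to a silylium–IDPi ion pair that O-silylates dienone 4; the pentadienyl cation sits in the chiral anion pocket, 6 attacks one of the two enantiotopic β-carbons (C10) anti to the CH2OTBS group, and silyl transfer from the C8 oxocarbenium back to the anion closes the cycle, leaving ring A as its TBS dienol ether and C8 as the free ketone, so C1, C9 and C10 are set together under catalyst control; the closest known reactions are silylium-IDPi-catalysed Mukaiyama–Michael additions of silyl ketene acetals to α,β-unsaturated esters and organocatalytic desymmetrisations of 4,4-disubstituted cyclohexadienones.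

**Step 10**
Reactants: 12 C9–C10 Michael adduct; 11 (3Z)-4-iodo-2-methylidenebut-3-enal
Product: 14 C7 aldol adduct (7,9-trans dioxanone), via lithium enolate 13 (not isolated)
Conditions: LiN(i-Pr)2, THF, −78 °C; then 11, −78 °C; AcOH quench
Reagents that add atoms: lithium diisopropylamide, [Li+].CC(C)[N-]C(C)C (lithium of 13 only)
Why: Kinetic deprotonation at the unsubstituted C7 and 1,2-aldol addition anti to the pseudo-axial C9 substituent give the 7,9-trans dioxanone (C7 as in 35); the ring-A carbonyl is masked, and the C6 carbinol forms as a mixture that is erased in step 25.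

**Step 11**
Reactants: 14 C7 aldol adduct
Product: 15 ring-A enone with C6/C7 dioxolane and free C9–OH
Conditions: CSA (0.2 equiv), acetone, H2O (2 equiv), 0 °C to rt
Reagents that add atoms: none
Why: Acid-catalysed transketalisation moves the acetonide from the strained dioxanone (O7/O9) to the vicinal C6/C7 diol (five-membered dioxolane, the thermodynamic sink), which frees only O9, while the silyl dienol ether is hydrolysed to the enone; no stereocentre is touched and the neopentyl TBS ether survives.

**Step 12**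
Reactants: 15 ring-A enone with free C9–OH
Product: 16 C9 acetate
Conditions: Ac2O, pyridine, DMAP (cat.), CH2Cl2, 0 °C
Reagents that add atoms: acetic anhydride, CC(=O)OC(C)=O
Why: Acylation of the only free hydroxyl puts the C9 acetate of the target in place and blocks O9 from later lactonisation.

**Step 13**
Reactants: 16 C9 acetate
Product: 17 ring-A TBS dienol ether
Conditions: TBSOTf (1.1 equiv), Et3N, CH2Cl2, −78 °C
Reagents that add atoms: tert-butyldimethylsilyl trifluoromethanesulfonate, CC(C)(C)[Si](C)(C)OS(=O)(=O)C(F)(F)F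
Why: Soft enolisation: the unhindered, more Lewis-basic enone is silylated and deprotonated at C11 (kinetic α′ site) to the cross-conjugated dienol ether, which masks the ring-A carbonyl and fixes C11 as the later nucleophilic carbon, whereas the flanked α,α′-dioxygenated C8 ketone does not enolise at −78 °C.

**Step 14**
Reactants: 17 ring-A TBS dienol ether; 18 ethyl propanoate
Product: 20 C8 tertiary alcohol ester, via lithium ester enolate 19 (not isolated)
Conditions: 18, LiN(i-Pr)2, THF, −78 °C; then 17, −78 °C; AcOH quench at −78 °C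
Reagents that add atoms: lithium diisopropylamide, [Li+].CC(C)[N-]C(C)C (lithium of 19 only)
Why: Aldol addition of the ester enolate to the only free ketone under Cram-chelate control through the dioxolane oxygen at C7, reinforced by Felkin–Anh control from the C9 acetoxy group, puts C17 on the face that gives the C8 configuration of 35; C17 forms as a mixture (settled in step 18).

**Step 15**
Reactants: 20 C8 tertiary alcohol ester
Product: 21 C11 Mannich base (ring-A enone)
Conditions: dimethylmethylideneammonium iodide, CH2Cl2, 0 °C to rt; aq. NaHCO3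
Reagents that add atoms: dimethylmethylideneammonium iodide, C=[N+](C)C.[I-]
Why: Mannich reaction of the silyl dienol ether with the preformed iminium ion occurs only at C11 (α′ terminus) and brings in C20 as a stable aminomethyl group; C11 is an inconsequential epimer mixture.

**Step 16**
Reactants: 21 C11 Mannich base
Product: 22 γ-lactone with free C2–OH and C6–OH
Conditions: AcOH/H2O/THF (3:1:1), 45 °C; NaHCO3 work-up
Reagents that add atoms: none
Why: Acidic hydrolysis removes the acetonide and the primary silyl ether, and the freed C7–OH closes the five-membered lactone on the ethyl ester (γ preferred over δ; O9 is blocked as acetate).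

**Step 17**
Reactants: 22 γ-lactone with free C2–OH and C6–OH
Product: 24 C6 TBS ether of the O2/O14 boronate, via cyclic phenylboronate 23 (not isolated)
Conditions: PhB(OH)2 (1.1 equiv), i-Pr2NEt (0.2 equiv), 4 Å sieves, PhMe, 50 °C; then TBSOTf, 2,6-lutidine, −40 °C
Reagents that add atoms: phenylboronic acid, OB(O)c1ccccc1; tert-butyldimethylsilyl trifluoromethanesulfonate, CC(C)(C)[Si](C)(C)OS(=O)(=O)C(F)(F)F
Why: Boronic acid hemiester oxa-Michael addition: the C2–O–B(Ph)–OH hemiester delivers its B–OH to C14 of the enone through a six-membered 1,3,2-dioxaborinane, so the new C14–O bond is necessarily cis to C2 (α, as in 35), and the cyclic boronate then masks O2 and O14 while the only free secondary hydroxyl (C6) is silylated.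

**Step 18**
Reactants: 24 C6 TBS ether of the O2/O14 boronate
Product: 26 α-methylene ketone boronate, via trimethylammonium iodide 25 (not isolated)
Conditions: CH3I, MeCN, rt; then DBU, rt, 12 h
Reagents that add atoms: iodomethane, CI (N-methyl of 25 only)
Why: N-Methylation and E1cB loss of trimethylamine (Mannich-base elimination) unveil the C11=C20 enone while O2 stays masked, and DBU equilibrates the lactone α-carbon C17 to the favoured epimer with CH3 trans to the bulky C9 substituent (17R, as in 35).

**Step 19**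
Reactants: 26 α-methylene ketone boronate
Product: 28 triol (C2–OH, 12α-OH, 14α-OH), via boronate allylic alcohol 27 (not isolated)
Conditions: NaBH4, CeCl3·7H2O, MeOH/THF, −78 °C; then pinacol, rt
Reagents that add atoms: none
Why: Luche 1,2-reduction: hydride attacks C12 from the β face because the axial C14 oxygen blocks the α (axial) trajectory, giving the 12α-alcohol cis to O14, and transesterification with pinacol then frees O2 and O14.

**Step 20**
Reactants: 28 triol
Product: 29 11,20-epoxide
Conditions: VO(C5H7O2)2 (vanadyl bis(acetylacetonate), 5 mol %), t-BuOOH (decane), CH2Cl2, 0 °C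
Reagents that add atoms: tert-butyl hydroperoxide, CC(C)(C)OO
Why: Hydroxyl-directed epoxidation: the vanadium peroxide bound to the allylic C12–OH delivers oxygen to the α face of the exocyclic alkene (epoxide oxygen cis to O12, as in 35), and the silylated dienyl alkene has no directing group.

**Step 21**
Reactants: 29 11,20-epoxide
Product: 30 C2 aldehyde
Conditions: TEMPO (0.2 equiv), PhI(OAc)2, CH2Cl2, rt
Reagents that add atoms: none
Why: Oxoammonium oxidation is selective for the primary neopentyl alcohol over the hindered secondary and tertiary ones and gives a non-enolisable aldehyde.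

**Step 22**
Reactants: 30 C2 aldehyde
Product: 31 macrocycle (2-OH, 3Z-ene, 5(16)-methylidene, 6-OTBS)
Conditions: CrCl2 (15 equiv), NiCl2 (2 mol %), DMSO/THF 3:1, 2 mM, rt
Reagents that add atoms: none
Why: Nozaki–Hiyama–Kishi reaction: zerovalent nickel inserts into the alkenyl iodide, transmetallation gives an alkenylchromium that adds only to the aldehyde with retention of Z geometry, closing the ten-membered ring; with the carbonyl oxygen turned toward the C15 methyl and the tethered nucleophile coming from the C10 side, anti to C1–C14, the 2S alcohol is expected.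

**Step 23**
Reactants: 31 macrocycle
Product: 32 2,9,12,14-tetraacetate
Conditions: Ac2O, pyridine, DMAP (cat.), CH2Cl2, rt
Reagents that add atoms: acetic anhydride, CC(=O)OC(C)=O
Why: DMAP-catalysed acylation of the three secondary alcohols completes the four acetates (O9 has carried its acetate since step 12), while the hindered tertiary C8–OH does not react.

**Step 24**
Reactants: 32 2,9,12,14-tetraacetate
Product: 33 C6 allylic alcohol
Conditions: HF·pyridine, pyridine, THF, 0 °C
Reagents that add atoms: none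
Why: Buffered fluoride cleavage of the last silyl ether; acetates, lactone and the hindered epoxide tolerate it.

**Step 25**
Reactants: 33 C6 allylic alcohol
Product: 35 CNP0128637.1, via C6 mesylate 34 (not isolated)
Conditions: CH3SO2Cl, Et3N, CH2Cl2, −20 °C; then LiCl, DMF, 0 °C to rt
Reagents that add atoms: methanesulfonyl chloride, CS(=O)(=O)Cl (sulfonyl group of 34 only); lithium chloride, [Li+].[Cl-]
Why: Mesylation of the only secondary alcohol and SN2′ displacement by chloride at the exocyclic CH2 (C16) moves the double bond into C5=C6, conjugated with C3=C4, with the ring enforcing the cis-in-ring (5E) geometry; the C6 stereocentre disappears and the primary conjugated chloride is also the thermodynamic allylic isomer.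

**Compound list**
1 | 1-methylcyclohexa-2,5-diene-1-carboxylic acid | CC1(C(=O)O)C=CCC=C1 | starting material
2 | (1-methylcyclohexa-2,5-dien-1-yl)methanol | CC1(CO)C=CCC=C1 | intermediate
3 | tert-butyldimethyl[(1-methylcyclohexa-2,5-dien-1-yl)methoxy]silane | CC1(CO[Si](C)(C)C(C)(C)C)C=CCC=C1 | intermediate
4 | 4-{[(tert-butyldimethylsilyl)oxy]methyl}-4-methylcyclohexa-2,5-dien-1-one (achiral) | CC1(CO[Si](C)(C)C(C)(C)C)C=CC(=O)C=C1 | intermediate
5 | 2,2-dimethyl-1,3-dioxan-5-one | CC1(C)OCC(=O)CO1 | starting material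
6 | tert-butyl[(2,2-dimethyl-4H-1,3-dioxin-5-yl)oxy]dimethylsilane | CC1(C)OCC(O[Si](C)(C)C(C)(C)C)=CO1 | intermediate
7 | but-3-yn-1-ol | C#CCCO | starting material
8 | 4-iodobut-3-yn-1-ol | OCCC#CI | intermediate
9 | (Z)-4-iodobut-3-en-1-ol | OCC/C=C\I | intermediate
10 | (Z)-4-iodobut-3-enal | O=CC/C=C\I | intermediate
11 | (3Z)-4-iodo-2-methylidenebut-3-enal | O=CC(=C)/C=C\I | intermediate
12 | Michael adduct: 2,2-dimethyl-1,3-dioxan-5-one bearing at C4 (= C9) the ring-A unit 3-(TBS-oxy)-6-(TBS-oxymethyl)-6-methylcyclohexa-2,4-dien-1-yl; C1, C9, C10 as in 35 (C9 chain cis to the C15 methyl) | O=C1COC(C)(C)O[C@H]1[C@H]1C=C(O[Si](C)(C)C(C)(C)C)C=C[C@]1(C)CO[Si](C)(C)C(C)(C)C | intermediate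
13 | lithium enolate of 12 (C7=C8–OLi) | [Li]OC1=COC(C)(C)O[C@H]1[C@H]1C=C(O[Si](C)(C)C(C)(C)C)C=C[C@]1(C)CO[Si](C)(C)C(C)(C)C | intermediate (not isolated)
14 | aldol adduct: 12 carrying at C7 (trans to the C9 substituent, C7 as in 35) the 1-hydroxy-4-iodo-2-methylidenebut-3(Z)-enyl group; C6 epimers | O=C1[C@H](C(O)C(=C)/C=C\I)OC(C)(C)O[C@H]1[C@H]1C=C(O[Si](C)(C)C(C)(C)C)C=C[C@]1(C)CO[Si](C)(C)C(C)(C)C | intermediate
15 | ring-A enone (4-(TBS-oxymethyl)-4-methylcyclohex-2-en-1-one) whose C10 carries C9H(OH)–C8(=O)–[C7/C6 2,2-dimethyl-1,3-dioxolane]–C5(=CH2)–(Z)-CH=CHI; C1, C7, C9, C10 as in 35 | O[C@H](C(=O)[C@H]1OC(C)(C)OC1C(=C)/C=C\I)[C@H]1CC(=O)C=C[C@]1(C)CO[Si](C)(C)C(C)(C)C | intermediate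
16 | C9 acetate of 15 | CC(=O)O[C@H](C(=O)[C@H]1OC(C)(C)OC1C(=C)/C=C\I)[C@H]1CC(=O)C=C[C@]1(C)CO[Si](C)(C)C(C)(C)C | intermediate
17 | ring-A TBS dienol ether of 16 (C11=C12(OTBS)–C13=C14) | CC(=O)O[C@H](C(=O)[C@H]1OC(C)(C)OC1C(=C)/C=C\I)[C@H]1C=C(O[Si](C)(C)C(C)(C)C)C=C[C@]1(C)CO[Si](C)(C)C(C)(C)C | intermediate
18 | ethyl propanoate | CCC(=O)OCC | starting material
19 | lithium enolate of ethyl propanoate (CH3 trans to OLi) | C/C=C(\OCC)O[Li] | intermediate (not isolated)
20 | C8 tertiary alcohol: 17 after addition of C17–C19 as the ethyl 2-methyl ester; C8 as in 35, C17 epimers | CC(=O)O[C@H]([C@](O)(C(C)C(=O)OCC)[C@H]1OC(C)(C)OC1C(=C)/C=C\I)[C@H]1C=C(O[Si](C)(C)C(C)(C)C)C=C[C@]1(C)CO[Si](C)(C)C(C)(C)C | intermediate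
21 | Mannich base: ring-A enone of 20 with CH2N(CH3)2 at C11 (C11 epimers) | CC(=O)O[C@H]([C@](O)(C(C)C(=O)OCC)[C@H]1OC(C)(C)OC1C(=C)/C=C\I)[C@H]1C(CN(C)C)C(=O)C=C[C@]1(C)CO[Si](C)(C)C(C)(C)C | intermediate
22 | γ-lactone (C7–O–C19) with free C2–OH, C6–OH and C8–OH, 9-OAc, ring-A Mannich-base enone | CC(=O)O[C@H]([C@]1(O)C(C)C(=O)O[C@H]1C(O)C(=C)/C=C\I)[C@H]1C(CN(C)C)C(=O)C=C[C@]1(C)CO | intermediate
23 | cyclic phenylboronate of 22 bridging O2 and the new 14α-oxygen (ring-A ketone) | CC(=O)O[C@H]([C@]1(O)C(C)C(=O)O[C@H]1C(O)C(=C)/C=C\I)[C@H]1C(CN(C)C)C(=O)C[C@@H]2OB(c3ccccc3)OC[C@]12C | intermediate (not isolated)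
24 | C6 TBS ether of 23 | CC(=O)O[C@H]([C@]1(O)C(C)C(=O)O[C@H]1C(O[Si](C)(C)C(C)(C)C)C(=C)/C=C\I)[C@H]1C(CN(C)C)C(=O)C[C@@H]2OB(c3ccccc3)OC[C@]12C | intermediate
25 | N-methyl quaternary ammonium iodide of 24 | CC(=O)O[C@H]([C@]1(O)C(C)C(=O)O[C@H]1C(O[Si](C)(C)C(C)(C)C)C(=C)/C=C\I)[C@H]1C(C[N+](C)(C)C)C(=O)C[C@@H]2OB(c3ccccc3)OC[C@]12C.[I-] | intermediate (not isolated)
26 | α-methylene ketone (C11=C20, C12=O) with O2/O14 boronate; C17 as in 35 | CC(=O)O[C@H]([C@]1(O)[C@@H](C)C(=O)O[C@H]1C(O[Si](C)(C)C(C)(C)C)C(=C)/C=C\I)[C@H]1C(=C)C(=O)C[C@@H]2OB(c3ccccc3)OC[C@]12C | intermediate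
27 | 12α-allylic alcohol with O2/O14 boronate | CC(=O)O[C@H]([C@]1(O)[C@@H](C)C(=O)O[C@H]1C(O[Si](C)(C)C(C)(C)C)C(=C)/C=C\I)[C@H]1C(=C)[C@H](O)C[C@@H]2OB(c3ccccc3)OC[C@]12C | intermediate (not isolated)
28 | triol: C2–OH, 12α-OH, 14α-OH; 6-OTBS; C11=C20 | CC(=O)O[C@H]([C@]1(O)[C@@H](C)C(=O)O[C@H]1C(O[Si](C)(C)C(C)(C)C)C(=C)/C=C\I)[C@H]1C(=C)[C@H](O)C[C@H](O)[C@]1(C)CO | intermediate
29 | 11,20-epoxide of 28 (epoxide oxygen α, cis to O12) | CC(=O)O[C@H]([C@]1(O)[C@@H](C)C(=O)O[C@H]1C(O[Si](C)(C)C(C)(C)C)C(=C)/C=C\I)[C@H]1[C@@]2(CO2)[C@H](O)C[C@H](O)[C@]1(C)CO | intermediate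
30 | C2 aldehyde of 29 | CC(=O)O[C@H]([C@]1(O)[C@@H](C)C(=O)O[C@H]1C(O[Si](C)(C)C(C)(C)C)C(=C)/C=C\I)[C@H]1[C@@]2(CO2)[C@H](O)C[C@H](O)[C@]1(C)C=O | intermediate
31 | macrocycle: briarane core with 2-OH (2S), 3Z-alkene, 5(16)-methylidene, 6-OTBS, 8-OH, 9-OAc, 12-OH, 14-OH, 11,20-epoxide, 7,19-lactone | O[C@H]1/C=C\C(=C)C(O[Si](C)(C)C(C)(C)C)[C@@H]2OC(=O)[C@H](C)[C@@]2(O)[C@@H](OC(C)=O)[C@H]2[C@@]3(CO3)[C@H](O)C[C@H](O)[C@]12C | intermediate
32 | 2,9,12,14-tetraacetate of 31 | CC(=O)O[C@H]1/C=C\C(=C)C(O[Si](C)(C)C(C)(C)C)[C@@H]2OC(=O)[C@H](C)[C@@]2(O)[C@@H](OC(C)=O)[C@H]2[C@@]3(CO3)[C@H](OC(C)=O)C[C@H](OC(C)=O)[C@]12C | intermediate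
33 | 6-hydroxy compound (TBS removed from 32) | CC(=O)O[C@H]1/C=C\C(=C)C(O)[C@@H]2OC(=O)[C@H](C)[C@@]2(O)[C@@H](OC(C)=O)[C@H]2[C@@]3(CO3)[C@H](OC(C)=O)C[C@H](OC(C)=O)[C@]12C | intermediate
34 | 6-methanesulfonate of 33 | CC(=O)O[C@H]1/C=C\C(=C)C(OS(C)(=O)=O)[C@@H]2OC(=O)[C@H](C)[C@@]2(O)[C@@H](OC(C)=O)[C@H]2[C@@]3(CO3)[C@H](OC(C)=O)C[C@H](OC(C)=O)[C@]12C | intermediate (not isolated)
35 | CNP0128637.1 (2,9,12,14-tetraacetoxy-16-chloro-11,20-epoxy-8-hydroxybriara-3Z,5E-dien-19,7-olide) | CC(=O)O[C@H]1/C=C\C(CCl)=C/[C@@H]2OC(=O)[C@H](C)[C@@]2(O)[C@@H](OC(C)=O)[C@H]2[C@@]3(CO3)[C@H](OC(C)=O)C[C@H](OC(C)=O)[C@]12C | target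

**Totals**
Total step count: 25. Longest linear sequence: 20 steps (7 to 35 through steps 5–8 and 10–25; equally 1 to 35 through steps 1–3 and 9–25).

**Three steps most likely to fail**

Step 9 (the proposed new method). Risks are slow addition at the β-carbon next to the quaternary centre and insufficient enantio- or diastereocontrol. The fallback uses known auxiliary chemistry, sets out from 5 (with 4) and comes back at 12. Ketone 5 is condensed with (S)-1-amino-2-(methoxymethyl)pyrrolidine to the SAMP hydrazone F1. F1 is deprotonated with LiN(i-Pr)2, turned into the azaenolate cuprate with CuI and added 1,4 to dienone 4 in the presence of TBSCl, giving the hydrazone silyl dienol ether F2 (the enantiomeric auxiliary is used if the sense is opposite). Two-phase cleavage of the hydrazone with saturated aqueous oxalic acid/Et2O returns 12.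

Step 22. Risks are oligomers and the wrong or mixed C2 configuration. The fallback sets out from 30 and comes back at 31, and no longer relies on the addition step for C2. The closure is run as before; the C2-epimeric macrocyclic carbinol F3 (or the epimer mixture) is oxidised with MnO2, which touches only the allylic C2–OH, to the macrocyclic dienone F4. F4 is then reduced under reagent control with the enantiomer of 2-methyl-CBS-oxazaborolidine/BH3·SMe2 that gives 2S, returning 31.

Step 25. Risks are direct SN2 at C6 and attack of chloride on the epoxide. The fallback sets out from 33 and comes back at 35. The allylic hydroxyl is transposed 1,3 with (C6H5)3SiOReO3 (2 mol %, Et2O, 0 °C) to the thermodynamically favoured primary, conjugated 16-alcohol F5, which already has the C5=C6 bond. F5 is chlorinated at the primary carbon with N-chlorosuccinimide/PPh3 (CH2Cl2, 0 °C), without allylic shift, to give 35.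

**Further compounds**
F1 | step 9 | SAMP hydrazone of 2,2-dimethyl-1,3-dioxan-5-one | COC[C@@H]1CCCN1N=C1COC(C)(C)OC1
F2 | step 9 | SAMP hydrazone of 12 (ring A as TBS dienol ether) | COC[C@@H]1CCCN1N=C1COC(C)(C)O[C@H]1[C@H]1C=C(O[Si](C)(C)C(C)(C)C)C=C[C@]1(C)CO[Si](C)(C)C(C)(C)C
F3 | step 22 | C2 epimer of 31 | O[C@@H]1/C=C\C(=C)C(O[Si](C)(C)C(C)(C)C)[C@@H]2OC(=O)[C@H](C)[C@@]2(O)[C@@H](OC(C)=O)[C@H]2[C@@]3(CO3)[C@H](O)C[C@H](O)[C@]12C
F4 | step 22 | macrocyclic C2 ketone (2-oxo analogue of 31) | O=C1/C=C\C(=C)C(O[Si](C)(C)C(C)(C)C)[C@@H]2OC(=O)[C@H](C)[C@@]2(O)[C@@H](OC(C)=O)[C@H]2[C@@]3(CO3)[C@H](O)C[C@H](O)[C@]12C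
F5 | step 25 | 16-hydroxy-3Z,5E-diene isomer of 33 | CC(=O)O[C@H]1/C=C\C(CO)=C/[C@@H]2OC(=O)[C@H](C)[C@@]2(O)[C@@H](OC(C)=O)[C@H]2[C@@]3(CO3)[C@H](OC(C)=O)C[C@H](OC(C)=O)[C@]12C
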